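The three phenols are masked as benzyl ethers. Ring C is then cut at O1–C8a, C4–C4a and O1–C2 at once, which leaves a ring-A aryne and a ring-B arylpropiolic acid.
Enabling feature: on ring A, C8a (bearing O1) and C4a (bearing the C4 carbonyl) are direct neighbours and the C5 oxygen flanks C4a. A 3-alkoxybenzyne leaves this pattern after taking up the oxygen and the acyl carbon of a carboxylic acid.
Ring A, forward: 3,5-bis(benzyloxy)phenol is brominated at C2, O-silylated, and converted into the ortho-silylaryl triflate by a silyl shift and triflation.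
Ring B, forward: 2,6-dimethoxyphenol is benzylated and diiodinated to a symmetric diiodide. One iodine becomes the 5'-methoxy group and the other is coupled with propiolic acid.
Rings A and B are bought. Ring C is the only ring built and arises when the two halves are joined, and hydrogenolysis then frees the three hydroxyl groups.
The target has no stereocentre and no stereogenic double bond, so there is no stereochemistry to control.

Key step: step 9

Assumption: 3,5-bis(benzyloxy)phenol, 2,6-dimethoxyphenol and propiolic acid are taken as purchasable. Flavone numbering (O1, C2 to C8a, primed positions on ring B) is used throughout.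

Step 1
Reactants: 1 3,5-bis(benzyloxy)phenol
Product: 2 3,5-bis(benzyloxy)-2-bromophenol
Conditions: NBS (1.0 equiv), CH2Cl2, −78 °C to rt
Reagents that add atoms: N-bromosuccinimide, O=C1CCC(=O)N1Br
Why: Electrophilic aromatic bromination should favour C2, which is ortho to the hydroxyl and para to a benzyloxy group, occurs twice and is less crowded than C4 between two benzyloxy groups, while one equivalent of NBS in the cold holds the reaction at the monobromide.

Step 2
Reactants: 2 3,5-bis(benzyloxy)-2-bromophenol
Product: 3 [3,5-bis(benzyloxy)-2-bromophenoxy]trimethylsilane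
Conditions: HMDS, THF, reflux; volatiles removed under vacuum
Reagents that add atoms: hexamethyldisilazane, C[Si](C)(C)N[Si](C)(C)C
Why: O-silylation of a phenol with HMDS is driven by loss of ammonia and leaves only volatile material, so the silyl ether can be used crude.

Step 3
Reactants: 3 [3,5-bis(benzyloxy)-2-bromophenoxy]trimethylsilane
Product: 6 3,5-bis(benzyloxy)-2-(trimethylsilyl)phenyl trifluoromethanesulfonate, via aryllithium 4 (not isolated), via lithium 2-silylphenoxide 5 (not isolated)
Conditions: n-BuLi (1.1 equiv), THF, −100 to −78 °C; then Tf2O, −100 to −78 °C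
Reagents that add atoms: trifluoromethanesulfonic anhydride, O=S(=O)(OS(=O)(=O)C(F)(F)F)C(F)(F)F
Why: Bromine–lithium exchange outruns benzylic deprotonation at this temperature, aryllithium 4 takes the silyl group from oxygen (retro-Brook 1,3-shift), and the freed phenoxide 5 is sulfonylated, which is the standard entry to ortho-silylaryl triflates.

Step 4
Reactants: 7 2,6-dimethoxyphenol
Product: 8 2-(benzyloxy)-1,3-dimethoxybenzene
Conditions: BnBr, K2CO3, DMF, 60 °C
Reagents that add atoms: benzyl bromide, BrCc1ccccc1
Why: Williamson ether synthesis on a phenoxide puts on the future 3'-O protecting group and switches off the para-directing power of the free phenol.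

Step 5
Reactants: 8 2-(benzyloxy)-1,3-dimethoxybenzene
Product: 9 3-(benzyloxy)-1,5-diiodo-2,4-dimethoxybenzene
Conditions: I2 (2.2 equiv), AgO2CCF3 (2.2 equiv), CH2Cl2, 0 °C to rt, dark
Reagents that add atoms: iodine, II
Why: In this electrophilic aromatic iodination C4 and C6 of 8 are each ortho to one methoxy group and para to the other, whereas C5 lies only para to the twisted benzyloxy group, so both iodines should enter symmetrically and no regioisomer question remains.

Step 6
Reactants: 9 3-(benzyloxy)-1,5-diiodo-2,4-dimethoxybenzene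
Product: 12 3-(benzyloxy)-5-iodo-2,4-dimethoxyphenol, via arylmagnesium chloride 10 (not isolated), via dimethyl arylboronate 11 (not isolated)
Conditions: i-PrMgCl·LiCl (1.05 equiv), THF, −20 °C; B(OMe)3, −20 °C to rt; then AcOH, 30% aq H2O2, 0 °C to rt
Reagents that add atoms: hydrogen peroxide, OO
Why: The two iodines are equivalent by symmetry, iodine–magnesium exchange should stop after one of them because arylmagnesium 10 resists a second exchange, and borylation followed by peroxide oxidation (aryl shift from boron to oxygen) is the standard way from an aryl metal to a phenol.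

Step 7
Reactants: 12 3-(benzyloxy)-5-iodo-2,4-dimethoxyphenol
Product: 13 3-(benzyloxy)-1-iodo-2,4,5-trimethoxybenzene
Conditions: MeI, K2CO3, acetone, reflux
Reagents that add atoms: iodomethane, CI
Why: Williamson methylation of the only free phenol completes the 2',4',5'-trimethoxy-3'-benzyloxy pattern with the iodine at the future C1'.

Step 8
Reactants: 13 3-(benzyloxy)-1-iodo-2,4,5-trimethoxybenzene; 14 propiolic acid
Product: 15 3-[3-(benzyloxy)-2,4,5-trimethoxyphenyl]prop-2-ynoic acid
Conditions: Pd(PPh3)4 (2.5 mol %), DBU (2.4 equiv), DMSO, 35 °C; then aq HCl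
Reagents that add atoms: none
Why: This is a copper-free Sonogashira-type coupling of an aryl iodide with propiolic acid, in which oxidative addition of the iodide to zerovalent palladium is easy and the low temperature keeps the arylpropiolate from losing CO2.

Step 9
Reactants: 6 3,5-bis(benzyloxy)-2-(trimethylsilyl)phenyl trifluoromethanesulfonate (1.5 equiv); 15 3-[3-(benzyloxy)-2,4,5-trimethoxyphenyl]prop-2-ynoic acid
Product: 20 5,7,3'-tris(benzyloxy)-2',4',5'-trimethoxyflavone, via cesium arylpropiolate 16 (not isolated), via 3,5-bis(benzyloxy)benzyne 17 (not isolated), via aryl anion adduct 18 (not isolated), via cesium ortho-alkynoylphenoxide 19 (not isolated)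
Conditions: CsF (4 equiv, dried), THF, sealed tube, 125 °C
Reagents that add atoms: none
Why: Fluoride strips the silyl group from 6 and triflate leaves to give aryne 17, CsF also converts 15 into carboxylate 16, whose oxygen adds to the aryne carbon that becomes C8a (O1–C8a), and aryl anion 18 then attacks its own ester carbonyl through a four-membered alkoxide that opens to phenoxide 19 (C4–C4a). The closest known reaction type is the insertion of arynes into the C–O bond of carboxylic acids to give ortho-hydroxyaryl ketones, which is known to continue to flavones when the acid is an arylpropiolic acid. Ring C, the only ring formed, closes by 6-endo-dig conjugate addition of the phenoxide oxygen of 19 to the alkyne carbon bearing ring B (O1–C2), and protonation at C3 completes the pyranone. No stereocentre is created. The step needs one orientation of addition, and the benzyloxy group next to the triple bond secures it: its inductive pull distorts the aryne so that the nucleophile enters at the remote carbon and the charge builds up beside the C–O bond, which places the carbonyl at C4a next to C5. It also needs acyl transfer to beat proton capture and 6-endo to beat 5-exo closure; the high temperature with dry, excess CsF serves the first and the Michael polarity of the ynone the second.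

Step 10
Reactants: 20 5,7,3'-tris(benzyloxy)-2',4',5'-trimethoxyflavone
Product: 21 5,7,3'-trihydroxy-2',4',5'-trimethoxyflavone
Conditions: H2 (1 atm), 10% Pd/C, EtOAc–MeOH, rt
Reagents that add atoms: none
Why: Catalytic hydrogenolysis cleaves the three aryl benzyl ethers while methyl ethers are inert and the conjugated C2–C3 double bond is reduced far more slowly, so the reaction is stopped after three equivalents of H2 are taken up.

Compound list
1 | 3,5-bis(benzyloxy)phenol | Oc1cc(OCc2ccccc2)cc(OCc2ccccc2)c1 | starting material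
2 | 3,5-bis(benzyloxy)-2-bromophenol | Oc1cc(OCc2ccccc2)cc(OCc2ccccc2)c1Br | intermediate
3 | [3,5-bis(benzyloxy)-2-bromophenoxy]trimethylsilane | C[Si](C)(C)Oc1cc(OCc2ccccc2)cc(OCc2ccccc2)c1Br | intermediate
4 | [2,4-bis(benzyloxy)-6-(trimethylsilyloxy)phenyl]lithium | C[Si](C)(C)Oc1cc(OCc2ccccc2)cc(OCc2ccccc2)c1[Li] | intermediate
5 | lithium 3,5-bis(benzyloxy)-2-(trimethylsilyl)phenoxide | [Li+].[O-]c1cc(OCc2ccccc2)cc(OCc2ccccc2)c1[Si](C)(C)C | intermediate
6 | 3,5-bis(benzyloxy)-2-(trimethylsilyl)phenyl trifluoromethanesulfonate | C[Si](C)(C)c1c(OCc2ccccc2)cc(OCc2ccccc2)cc1OS(=O)(=O)C(F)(F)F | intermediate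
7 | 2,6-dimethoxyphenol | COc1cccc(OC)c1O | starting material
8 | 2-(benzyloxy)-1,3-dimethoxybenzene | COc1cccc(OC)c1OCc1ccccc1 | intermediate
9 | 3-(benzyloxy)-1,5-diiodo-2,4-dimethoxybenzene | COc1c(I)cc(I)c(OC)c1OCc1ccccc1 | intermediate
10 | [3-(benzyloxy)-5-iodo-2,4-dimethoxyphenyl]magnesium chloride | COc1c(I)cc([Mg]Cl)c(OC)c1OCc1ccccc1 | intermediate
11 | dimethyl [3-(benzyloxy)-5-iodo-2,4-dimethoxyphenyl]boronate | COB(OC)c1cc(I)c(OC)c(OCc2ccccc2)c1OC | intermediate
12 | 3-(benzyloxy)-5-iodo-2,4-dimethoxyphenol | COc1c(I)cc(O)c(OC)c1OCc1ccccc1 | intermediate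
13 | 3-(benzyloxy)-1-iodo-2,4,5-trimethoxybenzene | COc1cc(I)c(OC)c(OCc2ccccc2)c1OC | intermediate
14 | propiolic acid | C#CC(=O)O | starting material
15 | 3-[3-(benzyloxy)-2,4,5-trimethoxyphenyl]prop-2-ynoic acid | COc1cc(C#CC(=O)O)c(OC)c(OCc2ccccc2)c1OC | intermediate
16 | cesium 3-[3-(benzyloxy)-2,4,5-trimethoxyphenyl]prop-2-ynoate | [Cs+].COc1cc(C#CC(=O)[O-])c(OC)c(OCc2ccccc2)c1OC | intermediate
17 | 3,5-bis(benzyloxy)benzyne (triple bond C1–C2, benzyloxy groups at C3 and C5) | C1#CC(OCc2ccccc2)=CC(OCc2ccccc2)=C1 | intermediate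
18 | cesium salt of the aryl anion 2-{3-[3-(benzyloxy)-2,4,5-trimethoxyphenyl]prop-2-ynoyloxy}-4,6-bis(benzyloxy)phenide | [Cs+].COc1cc(C#CC(=O)Oc2cc(OCc3ccccc3)cc(OCc3ccccc3)[c-]2)c(OC)c(OCc2ccccc2)c1OC | intermediate
19 | cesium 3,5-bis(benzyloxy)-2-{3-[3-(benzyloxy)-2,4,5-trimethoxyphenyl]prop-2-ynoyl}phenoxide | [Cs+].COc1cc(C#CC(=O)c2c([O-])cc(OCc3ccccc3)cc2OCc2ccccc2)c(OC)c(OCc2ccccc2)c1OC | intermediate
20 | 5,7,3'-tris(benzyloxy)-2',4',5'-trimethoxyflavone | COc1cc(-c2cc(=O)c3c(OCc4ccccc4)cc(OCc4ccccc4)cc3o2)c(OC)c(OCc2ccccc2)c1OC | intermediate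
21 | 5,7,3'-trihydroxy-2',4',5'-trimethoxyflavone | COc1cc(-c2cc(=O)c3c(O)cc(O)cc3o2)c(OC)c(O)c1OC | target

Total step count: 10 (three for ring A, five for ring B, two after the union).
Longest linear sequence: 7 (steps 4 to 10, from 2,6-dimethoxyphenol).

Steps most likely to fail

Step 9. Three things may go wrong:
- The aryl anion may pick up a proton before it reaches the ester carbonyl, so that the sequence stops at plain O-arylation.
- The propiolate may lose CO2 at 125 °C.
- Part of the phenoxide may close in the 5-exo sense.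

The fallback sets out from 2 and 15 and comes back to the route at 20. It keeps the phenol oxygen on ring A from the start and makes C4–C4a by acylation of a regiodefined aryllithium. Acid 15 would be coupled with MeNHOMe·HCl (EDC·HCl, N-methylmorpholine, CH2Cl2) to the Weinreb amide 3-[3-(benzyloxy)-2,4,5-trimethoxyphenyl]-N-methoxy-N-methylprop-2-ynamide F1. Bromophenol 2 would be protected with MOMCl and i-Pr2NEt as 1,5-bis(benzyloxy)-2-bromo-3-(methoxymethoxy)benzene F2. Bromine–lithium exchange on F2 (n-BuLi, THF, −78 °C) and addition of F1 should give 1-[2,4-bis(benzyloxy)-6-(methoxymethoxy)phenyl]-3-[3-(benzyloxy)-2,4,5-trimethoxyphenyl]prop-2-yn-1-one F3. HCl in MeOH would free 1-[2,4-bis(benzyloxy)-6-hydroxyphenyl]-3-[3-(benzyloxy)-2,4,5-trimethoxyphenyl]prop-2-yn-1-one F4, and catalytic DMAP in DMF would close ring C in the 6-endo sense to 20.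

Step 8. Oxidative addition into the electron-rich, ortho-substituted iodide may be slow. The product may also decarboxylate on palladium and couple a second time. The fallback sets out from 13 and comes back at 15, and it separates alkynylation from carboxylation. Sonogashira coupling of 13 with ethynyltrimethylsilane (PdCl2(PPh3)2, CuI, Et3N, 50 °C) should give {[3-(benzyloxy)-2,4,5-trimethoxyphenyl]ethynyl}trimethylsilane F5. K2CO3 in MeOH would remove the silyl group to give 3-(benzyloxy)-1-ethynyl-2,4,5-trimethoxybenzene F6. Deprotonation with n-BuLi in THF at −78 °C, a CO2 quench and acidification would then give 15.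

Step 1. Bromination may spread over C2 and C4 or run on to double substitution, so that the pure 2-bromo compound becomes hard to secure. The fallback sets out from 1 and comes back at 6. It replaces electrophilic substitution and the silyl shift by directed ortho-metalation.
- Phenol 1 and isopropyl isocyanate (catalytic Et3N, CH2Cl2) should give 3,5-bis(benzyloxy)phenyl isopropylcarbamate F7.
- In one flask, TBSOTf and TMEDA in Et2O would mask the N–H as 3,5-bis(benzyloxy)phenyl N-(tert-butyldimethylsilyl)-N-isopropylcarbamate F8.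
- n-BuLi/TMEDA at −78 °C would then metalate C2, the site flanked by the carbamate and a benzyloxy group, and TMSCl would give 3,5-bis(benzyloxy)-2-(trimethylsilyl)phenyl N-(tert-butyldimethylsilyl)-N-isopropylcarbamate F9.
- Acidic work-up would leave 3,5-bis(benzyloxy)-2-(trimethylsilyl)phenyl isopropylcarbamate F10.
- DBU and Et2NH in MeCN at 40 °C would release 3,5-bis(benzyloxy)-2-(trimethylsilyl)phenol F11, which PhNTf2 added to the same flask would convert into 6.

Further compounds
F1 | step 9 | 3-[3-(benzyloxy)-2,4,5-trimethoxyphenyl]-N-methoxy-N-methylprop-2-ynamide | COc1cc(C#CC(=O)N(C)OC)c(OC)c(OCc2ccccc2)c1OC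
F2 | step 9 | 1,5-bis(benzyloxy)-2-bromo-3-(methoxymethoxy)benzene | COCOc1cc(OCc2ccccc2)cc(OCc2ccccc2)c1Br
F3 | step 9 | 1-[2,4-bis(benzyloxy)-6-(methoxymethoxy)phenyl]-3-[3-(benzyloxy)-2,4,5-trimethoxyphenyl]prop-2-yn-1-one | COCOc1cc(OCc2ccccc2)cc(OCc2ccccc2)c1C(=O)C#Cc1cc(OC)c(OC)c(OCc2ccccc2)c1OC
F4 | step 9 | 1-[2,4-bis(benzyloxy)-6-hydroxyphenyl]-3-[3-(benzyloxy)-2,4,5-trimethoxyphenyl]prop-2-yn-1-one | COc1cc(C#CC(=O)c2c(O)cc(OCc3ccccc3)cc2OCc2ccccc2)c(OC)c(OCc2ccccc2)c1OC
F5 | step 8 | {[3-(benzyloxy)-2,4,5-trimethoxyphenyl]ethynyl}trimethylsilane | COc1cc(C#C[Si](C)(C)C)c(OC)c(OCc2ccccc2)c1OC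
F6 | step 8 | 3-(benzyloxy)-1-ethynyl-2,4,5-trimethoxybenzene | COc1cc(C#C)c(OC)c(OCc2ccccc2)c1OC
F7 | step 1 | 3,5-bis(benzyloxy)phenyl isopropylcarbamate | CC(C)NC(=O)Oc1cc(OCc2ccccc2)cc(OCc2ccccc2)c1
F8 | step 1 | 3,5-bis(benzyloxy)phenyl N-(tert-butyldimethylsilyl)-N-isopropylcarbamate | CC(C)N(C(=O)Oc1cc(OCc2ccccc2)cc(OCc2ccccc2)c1)[Si](C)(C)C(C)(C)C
F9 | step 1 | 3,5-bis(benzyloxy)-2-(trimethylsilyl)phenyl N-(tert-butyldimethylsilyl)-N-isopropylcarbamate | CC(C)N(C(=O)Oc1cc(OCc2ccccc2)cc(OCc2ccccc2)c1[Si](C)(C)C)[Si](C)(C)C(C)(C)C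
F10 | step 1 | 3,5-bis(benzyloxy)-2-(trimethylsilyl)phenyl isopropylcarbamate | CC(C)NC(=O)Oc1cc(OCc2ccccc2)cc(OCc2ccccc2)c1[Si](C)(C)C
F11 | step 1 | 3,5-bis(benzyloxy)-2-(trimethylsilyl)phenol | Oc1cc(OCc2ccccc2)cc(OCc2ccccc2)c1[Si](C)(C)C
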